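**Retrosynthetic overview**
1. Numbering (elemane): cyclohexane C5–C10; C10 is quaternary (CH3, vinyl C1=C2), C9 is CH2, C8 carries the angelate, C7/C6 carry the lactone (C11–C13), C5 carries the acrylic acid (C3, C4, C15); β is the face of the C10 methyl group.
2. Late stage: free acid from a 2-(trimethylsilyl)ethyl ester, angelate on the axial 8β-OH, both α-methylene groups by one double Mannich methylenation, 8β-OH by reduction of a C8 ketone, 6,12-lactone from an acetic ester arm on C7.
3. Key disconnection: ring bonds C9–C10 and C6–C7 are made in one flask from the acyclic enol ether 14, in which O6 is tied to C1 as an ether. A crossed [2+2] photocycloaddition forms C9–C10 (and C5–C6, with a temporary C6–C9 bond) in a 2-oxabicyclo[2.1.1]hexane; a Lewis acid then cuts the strained C6–C9 bond and replaces it by C6–C7.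
4. Enabling feature: O6 and O8 are 1,3-related across C7 in the cyclohexane, so with C8 as a ketone the ring is an aldol (β-alkoxy ketone) array. The vinyl group on C10 lets its inner carbon C1 hold the temporary ether to O6, which a Boord fragmentation later opens to vinyl and 6-OH.
5. Ring order: oxolane and cyclobutane (temporary) → oxygen-bridged cyclohexanone → bridge opened → γ-lactone. All ring stereocentres derive from the carbinol centre of (S)-glyceraldehyde acetonide, which is destroyed when the vinyl group appears.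

Key step: step 9

Remark on the chemistry: 1 and 5 are taken as purchasable, and the (R) carbinol configuration was chosen on the assumption that 14 reacts through its conformer of minimal A(1,2) strain (see step 9).

Step 1
Reactants: 1 (S)-2,2-dimethyl-1,3-dioxolane-4-carbaldehyde
Product: 2 (R)-4-ethynyl-2,2-dimethyl-1,3-dioxolane
Conditions: dimethyl (1-diazo-2-oxopropyl)phosphonate, K2CO3, MeOH, 0 → 25 °C
Reagents that add atoms: dimethyl (1-diazo-2-oxopropyl)phosphonate COP(=O)(OC)C(=[N+]=[N-])C(C)=O
Why: The Ohira–Bestmann homologation should convert the aldehyde into the terminal alkyne under mild carbonate conditions that leave the adjacent stereocentre, carried over from 1, untouched.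

Step 2
Reactants: 2 (R)-4-ethynyl-2,2-dimethyl-1,3-dioxolane
Product: 4 (R)-4-[(E)-1-iodoprop-1-en-2-yl]-2,2-dimethyl-1,3-dioxolane, via alkenylalane 3 (not isolated)
Conditions: Me3Al, Cp2ZrCl2 (0.2 equiv), CH2Cl2, 0 → 25 °C; then I2, THF, −30 → 0 °C
Reagents that add atoms: trimethylaluminium C[Al](C)C; iodine II
Why: The zirconium-catalysed Negishi carboalumination adds methyl and aluminium syn across the alkyne with methyl on the internal carbon, and iodinolysis with retention should give the E iodoalkene.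

Step 3
Reactants: 4 (R)-4-[(E)-1-iodoprop-1-en-2-yl]-2,2-dimethyl-1,3-dioxolane; 5 2-(trimethylsilyl)ethyl 2-bromoacetate
Product: 7 2-(trimethylsilyl)ethyl (E)-4-[(R)-2,2-dimethyl-1,3-dioxolan-4-yl]pent-3-enoate, via Reformatsky reagent 6 (not isolated)
Conditions: 5, Zn dust, THF, 40 °C; then 4, Pd(PPh3)4 (5 mol %), THF, 50 °C
Reagents that add atoms: none
Why: The Negishi cross-coupling of an alkenyl iodide with a zinc ester enolate proceeds with retention of alkene geometry and should give the β,γ-unsaturated ester without conjugation.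

Step 4
Reactants: 7 2-(trimethylsilyl)ethyl (E)-4-[(R)-2,2-dimethyl-1,3-dioxolan-4-yl]pent-3-enoate
Product: 8 2-(trimethylsilyl)ethyl (3E,5R)-5,6-dihydroxy-4-methylhex-3-enoate
Conditions: AcOH–H2O (4:1), 40 °C
Reagents that add atoms: none
Why: Acid-catalysed acetal hydrolysis should free the diol under conditions that the ester and the E alkene tolerate, the carbinol centre being unaffected.

Step 5
Reactants: 8 2-(trimethylsilyl)ethyl (3E,5R)-5,6-dihydroxy-4-methylhex-3-enoate
Product: 10 2-(trimethylsilyl)ethyl (3E,5R)-6-bromo-5-hydroxy-4-methylhex-3-enoate, via primary tosylate 9 (not isolated)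
Conditions: p-TsCl, Et3N, Bu2SnO (5 mol %), CH2Cl2, 0 °C; evaporate; then LiBr, acetone, 50 °C
Reagents that add atoms: lithium bromide [Li+].[Br-]
Why: Stannylene-catalysed sulfonylation is selective for the primary hydroxyl, and SN2 displacement by bromide at that carbon leaves the allylic carbinol centre untouched.

Step 6
Reactants: 11 4-(tert-butoxy)-4-oxobutanoic acid
Product: 12 tert-butyl 4-[methoxy(methyl)amino]-4-oxobutanoate
Conditions: MeNHOMe·HCl, EDC·HCl, N-methylmorpholine, CH2Cl2, 0 → 25 °C
Reagents that add atoms: N,O-dimethylhydroxylamine hydrochloride CNOC.Cl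
Why: Carbodiimide-mediated amide coupling should give the Weinreb amide without touching the tert-butyl ester.

Step 7
Reactants: 12 tert-butyl 4-[methoxy(methyl)amino]-4-oxobutanoate
Product: 13 tert-butyl 4-oxohex-5-ynoate
Conditions: HC≡CMgBr, THF, −20 → 0 °C; then 1 M HCl
Reagents that add atoms: ethynylmagnesium bromide C#C[Mg]Br
Why: In the Weinreb ketone synthesis the chelated tetrahedral adduct prevents over-addition, so the terminal ynone should form while the hindered ester survives.

Step 8
Reactants: 10 2-(trimethylsilyl)ethyl (3E,5R)-6-bromo-5-hydroxy-4-methylhex-3-enoate; 13 tert-butyl 4-oxohex-5-ynoate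
Product: 14 tert-butyl (5E)-6-({(2R,3E)-1-bromo-3-methyl-6-oxo-6-[2-(trimethylsilyl)ethoxy]hex-3-en-2-yl}oxy)-4-oxohex-5-enoate
Conditions: DABCO (10 mol %), CH2Cl2, 0 → 25 °C
Reagents that add atoms: none
Why: The amine-catalysed oxa-Michael addition of an alcohol to a terminal ynone should give the E β-alkoxy enone, with the carbinol centre of 10 retained because only its O–H bond reacts.

Step 9
Reactants: 14 tert-butyl (5E)-6-({(2R,3E)-1-bromo-3-methyl-6-oxo-6-[2-(trimethylsilyl)ethoxy]hex-3-en-2-yl}oxy)-4-oxohex-5-enoate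
Product: 16 bridged ketone tert-butyl 2-[7-(bromomethyl)-1-methyl-3-oxo-8-{2-oxo-2-[2-(trimethylsilyl)ethoxy]ethyl}-6-oxabicyclo[3.2.1]octan-4-yl]acetate, via cyclobutane photoadduct 15 (not isolated)
Conditions: hν (λ > 290 nm, Pyrex), MeCN, 20 °C; evaporate; then Sc(OTf)3 (10 mol %), CH2Cl2, 0 → 25 °C
Reagents that add atoms: none
Why: Proposed new method: excitation of the β-alkoxy enone gives its triplet, whose β-carbon (C6) bonds to the alkene CH (C5) in a five-membered closure and whose α-carbon (C9) then closes onto the methyl-bearing carbon (C10), the crossed mode that a two-atom tether enforces, so that the strained 2-oxabicyclo[2.1.1]hexane 15 forms; 15 is a donor–acceptor cyclobutane (ring oxygen on C6, ketone on C9), and Sc(OTf)3 should cleave the C6–C9 bond with release of strain to an oxolanyl oxocarbenium ion and a scandium enolate, which after proton transfer to the other α-carbon (C7) closes the cyclohexanone by a 6-(enolendo)-exo-trig aldol-type addition. The closest known reaction types are the crossed intramolecular [2+2] photocycloaddition of 3-(allyloxy)enones and 3-(allyloxy)acrylates, the de Mayo retro-aldol opening of enone–alkene photoadducts, the Lewis acid opening of alkoxy-substituted donor–acceptor cyclobutanes and the acid-mediated addition of ketone enols to cyclic oxocarbenium ions; what is new is their relay into a ring expansion. C10 and C5 are set in the photocycloaddition by the E geometry of the alkene (the ester arm stays trans to the tether carbon) and by the carbinol centre, which should react through the conformer with its hydrogen eclipsing the vinylic methyl group (minimal A(1,2) strain) so that the enone adds to the alkene face anti to the bromomethyl group; C6 is fixed because the tethered enol can reach the oxocarbenium carbon from one face only, and C7 should end with its arm equatorial in the bridged chair (cis to the oxygen bridge), the epimer that step 10 corrects. The step needs crossed instead of straight cycloaddition (secured by the two-atom tether), cleavage of only the cyclobutane bond that lies between the donor oxygen and the acceptor ketone, and reclosure through C7 instead of C9 (C9 can only return the strained cyclobutane, C7 gives the unstrained six-membered ring).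

Step 10
Reactants: 16 bridged ketone tert-butyl 2-[7-(bromomethyl)-1-methyl-3-oxo-8-{2-oxo-2-[2-(trimethylsilyl)ethoxy]ethyl}-6-oxabicyclo[3.2.1]octan-4-yl]acetate
Product: 18 hydroxy ketone tert-butyl 2-[4-ethenyl-6-hydroxy-4-methyl-2-oxo-5-{2-oxo-2-[2-(trimethylsilyl)ethoxy]ethyl}cyclohexyl]acetate, via C7-epimeric hydroxy ketone 17 (not isolated)
Conditions: Zn dust, AcOH, EtOH, 60 °C; filter, evaporate; then imidazole, CHCl3, 25 °C
Reagents that add atoms: none
Why: The Boord fragmentation (zinc-induced reductive β-elimination of the β-bromo ether) should open the oxygen bridge to the C10 vinyl group and the 6α-hydroxyl, after which imidazole-mediated keto–enol equilibration moves the C7 arm into the equatorial position, trans to the hydroxyl and cis to the C5 arm.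

Step 11
Reactants: 18 hydroxy ketone tert-butyl 2-[4-ethenyl-6-hydroxy-4-methyl-2-oxo-5-{2-oxo-2-[2-(trimethylsilyl)ethoxy]ethyl}cyclohexyl]acetate
Product: 19 keto lactone 2-(trimethylsilyl)ethyl 2-(6-ethenyl-6-methyl-2,4-dioxooctahydro-1-benzofuran-7-yl)acetate
Conditions: TFA, CH2Cl2, 0 → 25 °C
Reagents that add atoms: none
Why: Acidolysis of the tert-butyl ester and lactonisation of the resulting acid onto the trans-diequatorial 6-hydroxyl should give the trans-fused γ-lactone, the primary silylethyl ester on the C5 arm being inert to these conditions.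

Step 12
Reactants: 19 keto lactone 2-(trimethylsilyl)ethyl 2-(6-ethenyl-6-methyl-2,4-dioxooctahydro-1-benzofuran-7-yl)acetate
Product: 20 hydroxy lactone 2-(trimethylsilyl)ethyl 2-(6-ethenyl-4-hydroxy-6-methyl-2-oxooctahydro-1-benzofuran-7-yl)acetate
Conditions: LiBH(s-Bu)3, THF, −78 °C; then AcOH
Reagents that add atoms: none
Why: In this hydride reduction the bulky borohydride should attack the C8 ketone equatorially, away from the syn-axial C10 methyl group, and so deliver the axial 8β-alcohol.

Step 13
Reactants: 20 hydroxy lactone 2-(trimethylsilyl)ethyl 2-(6-ethenyl-4-hydroxy-6-methyl-2-oxooctahydro-1-benzofuran-7-yl)acetate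
Product: 21 silyl ether 2-(trimethylsilyl)ethyl 2-{6-ethenyl-6-methyl-2-oxo-4-[(triethylsilyl)oxy]octahydro-1-benzofuran-7-yl}acetate
Conditions: Et3SiOTf, 2,6-lutidine, CH2Cl2, −78 → 0 °C
Reagents that add atoms: triethylsilyl trifluoromethanesulfonate CC[Si](CC)(CC)OS(=O)(=O)C(F)(F)F
Why: Silylation with the silyl triflate should protect the hindered axial hydroxyl so that it cannot attack the neighbouring lactone during the enolate chemistry of step 14.

Step 14
Reactants: 21 silyl ether 2-(trimethylsilyl)ethyl 2-{6-ethenyl-6-methyl-2-oxo-4-[(triethylsilyl)oxy]octahydro-1-benzofuran-7-yl}acetate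
Product: 24 bis-methylene compound 2-(trimethylsilyl)ethyl 2-{6-ethenyl-6-methyl-3-methylidene-2-oxo-4-[(triethylsilyl)oxy]octahydro-1-benzofuran-7-yl}prop-2-enoate, via bis-Mannich base 22 (not isolated), via bis-ammonium diiodide 23 (not isolated)
Conditions: LiN(i-Pr)2 (2.5 equiv), THF, −78 °C; CH2=NMe2 I, −78 → 0 °C; then MeI, MeOH, 25 °C; then aq. NaHCO3, EtOAc, 25 °C
Reagents that add atoms: N,N-dimethylmethyleneiminium iodide C[N+](C)=C.[I-]
Why: A double Mannich α-methylenation (aminomethylation of the lactone and ester enolates, exhaustive N-methylation, elimination of trimethylamine) should install both exocyclic methylene groups at once, the two new carbons being sp2 so that no stereocentre arises.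

Step 15
Reactants: 24 bis-methylene compound 2-(trimethylsilyl)ethyl 2-{6-ethenyl-6-methyl-3-methylidene-2-oxo-4-[(triethylsilyl)oxy]octahydro-1-benzofuran-7-yl}prop-2-enoate
Product: 25 2-(trimethylsilyl)ethyl 2-(6-ethenyl-4-hydroxy-6-methyl-3-methylidene-2-oxooctahydro-1-benzofuran-7-yl)prop-2-enoate
Conditions: AcOH–THF–H2O (3:1:1), 35 °C
Reagents that add atoms: none
Why: Mild acid hydrolysis should cleave the triethylsilyl ether while the silylethyl ester, which needs fluoride, and both Michael acceptors stay intact.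

Step 16
Reactants: 25 2-(trimethylsilyl)ethyl 2-(6-ethenyl-4-hydroxy-6-methyl-3-methylidene-2-oxooctahydro-1-benzofuran-7-yl)prop-2-enoate; 26 (2Z)-2-methylbut-2-enoic acid
Product: 28 2-(trimethylsilyl)ethyl 2-[(3aR,4R,6S,7R,7aR)-6-ethenyl-6-methyl-3-methylidene-4-{[(2Z)-2-methylbut-2-enoyl]oxy}-2-oxooctahydro-1-benzofuran-7-yl]prop-2-enoate, via mixed anhydride 27 (not isolated)
Conditions: 26, 2,4,6-trichlorobenzoyl chloride, Et3N, toluene, 25 °C; then 25, toluene, 80 °C
Reagents that add atoms: none
Why: A Yamaguchi-type mixed anhydride esterification run without a nucleophilic amine catalyst should acylate the axial hydroxyl with retention at C8 and avoid the addition–elimination pathway that turns angelates into tiglates.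

Step 17
Reactants: 28 2-(trimethylsilyl)ethyl 2-[(3aR,4R,6S,7R,7aR)-6-ethenyl-6-methyl-3-methylidene-4-{[(2Z)-2-methylbut-2-enoyl]oxy}-2-oxooctahydro-1-benzofuran-7-yl]prop-2-enoate
Product: 29 2-[(3aR,4R,6S,7R,7aR)-6-ethenyl-6-methyl-3-methylidene-4-{[(2Z)-2-methylbut-2-enoyl]oxy}-2-oxooctahydro-1-benzofuran-7-yl]prop-2-enoic acid
Conditions: Bu4NF, AcOH, THF, 0 → 25 °C
Reagents that add atoms: none
Why: Fluoride-induced β-elimination of the 2-(trimethylsilyl)ethyl ester should release the acid under buffered conditions that spare the angelate and the lactone.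

**Compound list**
1 | (S)-2,2-dimethyl-1,3-dioxolane-4-carbaldehyde | O=C[C@@H]1COC(C)(C)O1 | starting material
2 | (R)-4-ethynyl-2,2-dimethyl-1,3-dioxolane | C#C[C@@H]1COC(C)(C)O1 | intermediate
3 | dimethyl{(E)-2-[(R)-2,2-dimethyl-1,3-dioxolan-4-yl]prop-1-en-1-yl}alane | C[Al](C)/C=C(C)/[C@@H]1COC(C)(C)O1 | intermediate
4 | (R)-4-[(E)-1-iodoprop-1-en-2-yl]-2,2-dimethyl-1,3-dioxolane | I/C=C(C)/[C@@H]1COC(C)(C)O1 | intermediate
5 | 2-(trimethylsilyl)ethyl 2-bromoacetate | BrCC(=O)OCC[Si](C)(C)C | starting material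
6 | bromo{2-oxo-2-[2-(trimethylsilyl)ethoxy]ethyl}zinc | Br[Zn]CC(=O)OCC[Si](C)(C)C | intermediate
7 | 2-(trimethylsilyl)ethyl (E)-4-[(R)-2,2-dimethyl-1,3-dioxolan-4-yl]pent-3-enoate | C[Si](C)(C)CCOC(=O)C/C=C(C)/[C@@H]1COC(C)(C)O1 | intermediate
8 | 2-(trimethylsilyl)ethyl (3E,5R)-5,6-dihydroxy-4-methylhex-3-enoate | C[Si](C)(C)CCOC(=O)C/C=C(C)/[C@@H](O)CO | intermediate
9 | 2-(trimethylsilyl)ethyl (3E,5R)-5-hydroxy-4-methyl-6-[(4-methylbenzenesulfonyl)oxy]hex-3-enoate | C[Si](C)(C)CCOC(=O)C/C=C(C)/[C@@H](O)COS(=O)(=O)c1ccc(C)cc1 | intermediate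
10 | 2-(trimethylsilyl)ethyl (3E,5R)-6-bromo-5-hydroxy-4-methylhex-3-enoate | C[Si](C)(C)CCOC(=O)C/C=C(C)/[C@@H](O)CBr | intermediate
11 | 4-(tert-butoxy)-4-oxobutanoic acid | CC(C)(C)OC(=O)CCC(=O)O | starting material
12 | tert-butyl 4-[methoxy(methyl)amino]-4-oxobutanoate | CC(C)(C)OC(=O)CCC(=O)N(C)OC | intermediate
13 | tert-butyl 4-oxohex-5-ynoate | CC(C)(C)OC(=O)CCC(=O)C#C | intermediate
14 | tert-butyl (5E)-6-({(2R,3E)-1-bromo-3-methyl-6-oxo-6-[2-(trimethylsilyl)ethoxy]hex-3-en-2-yl}oxy)-4-oxohex-5-enoate | CC(C)(C)OC(=O)CCC(=O)/C=C/O[C@@H](CBr)/C(C)=C/CC(=O)OCC[Si](C)(C)C | intermediate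
15 | tert-butyl 4-[3-(bromomethyl)-4-methyl-6-{2-oxo-2-[2-(trimethylsilyl)ethoxy]ethyl}-2-oxabicyclo[2.1.1]hexan-5-yl]-4-oxobutanoate (3R; bromomethyl on the side of the arm-bearing bridge carbon; ester arm anti and acyl group syn to the oxygen bridge) | BrC[C@@H]1O[C@H]2[C@@H](C(=O)CCC(=O)OC(C)(C)C)[C@]1(C)[C@@H]2CC(=O)OCC[Si](C)(C)C | intermediate
16 | tert-butyl 2-[7-(bromomethyl)-1-methyl-3-oxo-8-{2-oxo-2-[2-(trimethylsilyl)ethoxy]ethyl}-6-oxabicyclo[3.2.1]octan-4-yl]acetate (7R, bromomethyl exo; 8-substituent anti to the oxygen bridge; 4-substituent equatorial, cis to the oxygen bridge) | BrC[C@@H]1O[C@H]2[C@@H](CC(=O)OC(C)(C)C)C(=O)C[C@]1(C)[C@@H]2CC(=O)OCC[Si](C)(C)C | intermediate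
17 | tert-butyl 2-[4-ethenyl-6-hydroxy-4-methyl-2-oxo-5-{2-oxo-2-[2-(trimethylsilyl)ethoxy]ethyl}cyclohexyl]acetate, C7 epimer (elemane descriptors 5α-H, 6β-H, 7β-H, 10β-CH3) | C=C[C@]1(C)CC(=O)[C@H](CC(=O)OC(C)(C)C)[C@H](O)[C@H]1CC(=O)OCC[Si](C)(C)C | intermediate
18 | tert-butyl 2-[4-ethenyl-6-hydroxy-4-methyl-2-oxo-5-{2-oxo-2-[2-(trimethylsilyl)ethoxy]ethyl}cyclohexyl]acetate (5α-H, 6β-H, 7α-H, 10β-CH3; both arms and the hydroxyl equatorial) | C=C[C@]1(C)CC(=O)[C@@H](CC(=O)OC(C)(C)C)[C@H](O)[C@H]1CC(=O)OCC[Si](C)(C)C | intermediate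
19 | 2-(trimethylsilyl)ethyl 2-(6-ethenyl-6-methyl-2,4-dioxooctahydro-1-benzofuran-7-yl)acetate (trans-fused lactone; ring configuration as in 29) | C=C[C@]1(C)CC(=O)[C@H]2CC(=O)O[C@@H]2[C@H]1CC(=O)OCC[Si](C)(C)C | intermediate
20 | 2-(trimethylsilyl)ethyl 2-(6-ethenyl-4-hydroxy-6-methyl-2-oxooctahydro-1-benzofuran-7-yl)acetate (axial 8β-OH; ring configuration as in 29) | C=C[C@]1(C)C[C@@H](O)[C@H]2CC(=O)O[C@@H]2[C@H]1CC(=O)OCC[Si](C)(C)C | intermediate
21 | 2-(trimethylsilyl)ethyl 2-{6-ethenyl-6-methyl-2-oxo-4-[(triethylsilyl)oxy]octahydro-1-benzofuran-7-yl}acetate (ring configuration as in 29) | C=C[C@]1(C)C[C@@H](O[Si](CC)(CC)CC)[C@H]2CC(=O)O[C@@H]2[C@H]1CC(=O)OCC[Si](C)(C)C | intermediate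
22 | bis(dimethylaminomethyl) adduct of 21 at the lactone α-carbon and the ester α-carbon (mixture of epimers at these two carbons) | C=C[C@]1(C)C[C@@H](O[Si](CC)(CC)CC)[C@H]2C(CN(C)C)C(=O)O[C@@H]2[C@H]1C(CN(C)C)C(=O)OCC[Si](C)(C)C | intermediate
23 | bis(trimethylammoniomethyl) diiodide derived from 22 | C=C[C@]1(C)C[C@@H](O[Si](CC)(CC)CC)[C@H]2C(C[N+](C)(C)C)C(=O)O[C@@H]2[C@H]1C(C[N+](C)(C)C)C(=O)OCC[Si](C)(C)C.[I-].[I-] | intermediate
24 | 2-(trimethylsilyl)ethyl 2-{(3aS,4R,6S,7R,7aR)-6-ethenyl-6-methyl-3-methylidene-2-oxo-4-[(triethylsilyl)oxy]octahydro-1-benzofuran-7-yl}prop-2-enoate | C=C[C@]1(C)C[C@@H](O[Si](CC)(CC)CC)[C@H]2C(=C)C(=O)O[C@@H]2[C@H]1C(=C)C(=O)OCC[Si](C)(C)C | intermediate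
25 | 2-(trimethylsilyl)ethyl 2-[(3aR,4R,6S,7R,7aR)-6-ethenyl-4-hydroxy-6-methyl-3-methylidene-2-oxooctahydro-1-benzofuran-7-yl]prop-2-enoate | C=C[C@]1(C)C[C@@H](O)[C@H]2C(=C)C(=O)O[C@@H]2[C@H]1C(=C)C(=O)OCC[Si](C)(C)C | intermediate
26 | (2Z)-2-methylbut-2-enoic acid (angelic acid) | C/C=C(/C)C(=O)O | starting material
27 | (2Z)-2-methylbut-2-enoic 2,4,6-trichlorobenzoic anhydride | C/C=C(/C)C(=O)OC(=O)c1c(Cl)cc(Cl)cc1Cl | intermediate
28 | 2-(trimethylsilyl)ethyl 2-[(3aR,4R,6S,7R,7aR)-6-ethenyl-6-methyl-3-methylidene-4-{[(2Z)-2-methylbut-2-enoyl]oxy}-2-oxooctahydro-1-benzofuran-7-yl]prop-2-enoate | C=C[C@]1(C)C[C@@H](OC(=O)/C(C)=C\C)[C@H]2C(=C)C(=O)O[C@@H]2[C@H]1C(=C)C(=O)OCC[Si](C)(C)C | intermediate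
29 | 2-[(3aR,4R,6S,7R,7aR)-6-ethenyl-6-methyl-3-methylidene-4-{[(2Z)-2-methylbut-2-enoyl]oxy}-2-oxooctahydro-1-benzofuran-7-yl]prop-2-enoic acid | C=C[C@]1(C)C[C@@H](OC(=O)/C(C)=C\C)[C@H]2C(=C)C(=O)O[C@@H]2[C@H]1C(=C)C(=O)O | target

Total step count: 17. Longest linear sequence: 15 steps (steps 1–5 and 8–17, from 1 to 29).

**Steps most likely to fail**

Step 9 (proposed new method). After the cyclobutane opens, the oxocarbenium ion may lose the proton at C5 and scramble that centre, or the enol may not reach the distal α-carbon before the ion is consumed otherwise. The fallback sets out from 14 and uses known chemistry only. 14 would be irradiated as before and the photoadduct 15 isolated. Zn dust in AcOH/EtOH would then open the β-bromo ether by Boord fragmentation; the cyclobutanol so released collapses by the de Mayo retro-aldol to the 1,5-keto aldehyde F1, which already carries the vinyl group. An intramolecular aldol addition catalysed by dibenzylammonium trifluoroacetate in benzene at 25 °C would close the six-membered ring to the all-equatorial hydroxy ketone 18, where the route is rejoined.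

Step 10. The base equilibration may stall, or retro-aldol ring opening may set in and erode the C5 configuration. The fallback sets out from 17, isolated after the zinc stage. The 6-hydroxyl would be capped with Et3SiCl and imidazole in DMF to give the triethylsilyl ether F2, which cannot undergo retro-aldol cleavage. Equilibration with DBU in toluene at 60 °C would give the C7-epimeric silyl ether F3 with the arm equatorial, and AcOH–THF–H2O would remove the silyl group to return 18.

Step 16. Acylation of the hindered axial hydroxyl may be slow, and the angeloyl double bond may isomerise to the tigloyl geometry. The fallback sets out from 25 and builds the Z double bond on the substrate. 25 would be esterified with 2-[bis(2,2,2-trifluoroethoxy)phosphoryl]propanoic acid (DCC, DMAP, CH2Cl2) to the phosphonate ester F4. A Still–Gennari olefination with acetaldehyde (KN(SiMe3)2, 18-crown-6, THF, −78 °C) would then give the Z-configured ester 28, where the route is rejoined.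

Further compounds
F1 | step 9 | 1-tert-butyl 9-[2-(trimethylsilyl)ethyl] 6-ethenyl-7-formyl-6-methyl-4-oxononanedioate (configuration at the two stereocentres as in 18) | O=C[C@@H](CC(=O)OCC[Si](C)(C)C)[C@](C)(C=C)CC(=O)CCC(=O)OC(C)(C)C
F2 | step 10 | triethylsilyl ether of 17 at the 6-hydroxyl | C=C[C@]1(C)CC(=O)[C@H](CC(=O)OC(C)(C)C)[C@H](O[Si](CC)(CC)CC)[C@H]1CC(=O)OCC[Si](C)(C)C
F3 | step 10 | triethylsilyl ether of 18 at the 6-hydroxyl | C=C[C@]1(C)CC(=O)[C@@H](CC(=O)OC(C)(C)C)[C@H](O[Si](CC)(CC)CC)[C@H]1CC(=O)OCC[Si](C)(C)C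
F4 | step 16 | 2-[bis(2,2,2-trifluoroethoxy)phosphoryl]propanoate ester of 25 at the 8β-hydroxyl | C=C[C@]1(C)C[C@@H](OC(=O)C(C)P(=O)(OCC(F)(F)F)OCC(F)(F)F)[C@H]2C(=C)C(=O)O[C@@H]2[C@H]1C(=C)C(=O)OCC[Si](C)(C)C
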